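The data are calculated from invented constants; the scatter is artificial.

How far did the electrophile go in 10 d in north and in west, two flasks that differ in their free base, and which way does more base push it?

| flask | electrophile | free base | protonated nucleophile | protic impurity | remark | time |
|---|---|---|---|---|---|---|
| amber | 0.19 M | 0.95 equiv | 1.5 equiv | 0.095 M | run made earlier |  |
| blue | 0.19 M | 1.4 equiv | 1.5 equiv | 0.095 M | run made earlier |  |
| north | 0.19 M | 1.20 equiv | 1.50 equiv | 0.0950 M |  | 10 d |
| west | 0.19 M | 0.800 equiv | 1.50 equiv | 0.0950 M |  | 10 d |

| run | time / d | electrophile / % | target / % |
|---|---|---|---|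
| amber | 0.625 | 87 | 7 |
| amber | 0.833 | 85 | 8 |
| amber | 1.67 | 81 | 11 |
| amber | 2.50 | 78 | 9 |
| amber | 4.00 | 74 | 17 |
| amber | 8.00 | 70 | 12 |
| blue | 1.25 | 76 | 14 |
| blue | 2.50 | 65 | 18 |
| blue | 4.00 | 62 | 19 |
| blue | 5.00 | 56 | 18 |
| blue | 6.00 | 57 | 19 |
| blue | 8.00 | 55 | 23 |

(scatter of a reading: 2 percentage points)

1. part of the electrophile that has reacted at the end, north
2. part of the electrophile that has reacted at the end, west
3. what raising the equivalents of free base from its lowest to its highest value here does to the part of the electrophile that has reacted (changes below 5 percentage points count as none) (it falls / no change / it rises)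



Two numbers in the amber run did not seem to go together: it held 0.95 equiv of free base and 1.5 equiv of protonated nucleophile, yet the electrophile still read 70 % at 8.00 d. The cheapest way through that I found was one division. I divided the part reacted at the last reading by the equivalents of free base, and amber gave 0.316 while blue gave 0.321, although blue held 1.47 times the base. So at that reading the extent went with the base, the pattern of a limiting reagent. I named the mean, 0.319, the base yield s, the part of the electrophile reacted per equivalent of free base charged.

Amber had gained 4 percentage points over its last 4.00 d. At that pace the remaining 2.00 d were worth about one reading's scatter, 2 points, so I left them out. That gave me 38.2 % for north and 25.5 % for west, a rise of 13 points against the 5 points margin.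

The forecast said 40 %, 26 % and it rises, noting “That is close to one third of the base equivalents”. It stood slightly above mine, and it had carried its curves on to 10 d.

North gave 40.1 % and west 26.9 %, so it rises, by 13 points.

    electrophile + nucleophile → acid set free + target (k = 0.0710 L mol⁻¹ h⁻¹)
    nucleophile + acid set free ⇌ protonated nucleophile, settled at all times (K = 1400 L mol⁻¹)
    acid set free + free base ⇌ salt of the base, settled at all times (K = 3.20 × 10⁵ L mol⁻¹)
    target ⇌ isomer of the product (K = 1.40, k = 0.0660 h⁻¹)
    nucleophile + protic impurity → quenched reagent (k = 0.360 L mol⁻¹ h⁻¹)
    acid set free + target → side product (k = 0.0120 L mol⁻¹ h⁻¹)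

At 10 d, s came to 0.334 in north and 0.337 in west. A neighbour of north with 2.00 equiv of free base reached 70.2 %, where s gave 63.8 %. Just after the start, north used nucleophile on the protic impurity at 2.5 times the rate it used it on the electrophile, and half of that quenching up to 10 d was over by 0.411 d. At 10.0 d north still held, unbound, 0.019 % of its charged free base, the limiting reagent, against 60 % of its charged electrophile.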